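(The readings are simulated for substances that don't exist; the scatter is artificial.)

The rate constants of this flask are not given to us, so we look in the readings for one number that can stand in for them.

common to all: solid substrate 0.10 M

|  | reagent | temperature | remark | time |
|---|---|---|---|---|
| summer | 0.30 M | 90 °C | the very flask that is asked about, followed so far |  |
| autumn | 0.30 M | 75 °C | run made earlier |  |
| flask | 0.300 M | 90 °C |  | 20 h |

- summer (time / h: target / %): 1.50: 29.5; 2.50: 38.3; 4.00: 42.3; 8.00: 44.3; 12.0: 44.0; 20.0: 44.8
- autumn (time / h: target / %): 3.00: 43.9; 5.00: 64.2; 8.00: 77.7; 15.0: 86.5; 25.0: 88.6; 40.0: 91.1

(readings scatter by 1 percentage point)

- ochre: at 20 h raise the temperature by 10 K, then wait 20 h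
- grey: at 20 h take out 90% of the target then present, then wait 20 h
- amber: at 20 h add reagent, 50.0% of the amount charged, then wait 20 h
- violet: change nothing and wait 20 h more

- given per volume of solution although it is solid: solid substrate
- what is taken out of target is counted as made
- what was read earlier has a scatter of 1 percentage point, one standard deviation
- what may be going on: solid substrate <-> dissolved substrate; dissolved substrate + reagent -> target; reagent -> side product
- at the start none of the solid substrate is in solution
- additions bring no volume worth counting

1. target, in percent of the solid substrate first charged, at 20 h
2. the remedy with the largest gain of target, or "none" below 2 percentage points (ochre / grey / amber / violet / none)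
3. target present, with what was taken out counted in, in percent of the solid substrate first charged, after grey
4. target present, with what was taken out counted in, in percent of the solid substrate first charged, after violet

We build the flask up one process at a time. With the main step by itself, dissolved substrate + reagent → target, the 0.300 M of reagent stands above the 0.10 M of solid substrate, and the charge allows 100% target. The autumn run, at 75 °C, comes close with 91.1%.

Next we add the dissolving of the solid. This feeds [dissolved substrate] but makes no new target, so the number stays and the pace changes. We freeze [dissolved substrate] at a steady value, as a working assumption, while solid remains.

Then comes reagent → side product, and the number falls. The summer run reads 44.4% on average from 8.00 h to 20.0 h, with 55.6% of the substrate not turned into target. The autumn run, from the same charges, went higher, so we read the halt as the reagent's: on this reading it is the limiting reagent in spite of its excess. With [dissolved substrate] frozen and the temperature held at 90 °C, the two steps that use reagent divide it in a fixed ratio: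

target at the plateau / reagent charged = 44.4% × 0.10 M / 0.30 M = 14.8%

This is the reagent share, the target made per reagent charged, in the usual term a selectivity.

On our reckoning, waiting, heating and taking out target bring no reagent, so the flask stays at 44.4% and those options gain nothing. Amber brings 0.150 M of reagent:

gain = 14.8% × 0.150 M / 0.10 M = 22 percentage points

That is less than the 55.6% of substrate not turned into target at the plateau.

The forecast gives 44.4% at 20 h, 44.4% after grey and 44.4% after violet, and it chooses amber, with roughly 22 points gained. Its ground is this: “The plateau is therefore reagent exhaustion”.

The flask gives 43.2% at 20 h, 43.2% after grey and 43.2% after violet, and the best remedy is amber, with a gain of 28 points.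

    solid substrate ⇌ dissolved substrate, rate k1*(cs1 - [dissolved substrate]) while solid is left; crystals form when [dissolved substrate] > cs1 (solubility = 45.0 mM, k = 0.0438 min⁻¹)
    dissolved substrate + reagent → target (k = 0.0820 M⁻¹ min⁻¹, Ea = 63.0 kJ mol⁻¹)
    reagent → side product (k = 0.0137 min⁻¹, Ea = 125 kJ mol⁻¹)
    (constants at 90 °C)

At 20.0 h the flask holds 0% of its reagent charge and 45.0% as dissolved substrate. Amber reaches 70.8%, so the added reagent shows a share of 18.4%, above the 14.8% read from the summer run for the first charge. A neighbour flask, the same but charged with 0.12 M of reagent, should by the share give 17.8% target, and it gives 18.6%.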